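Abbreviations: Ts = 4-methylbenzenesulfonyl, An = 4-methoxyphenyl, Boc = tert-butoxycarbonyl. Ring A positions: 1 carries the ring CH2, 2 carries furan 2 C3, 3 the furan 2 oxygen, 4 the only hydrogen, 5 the furan 1 oxygen, 6 furan 1 C3.

## Analysis of the target

Target 28 is a hexacyclic resveratrol trimer built around a pentasubstituted benzene, ring A. Ring A is fused to two trans-2,3-diaryl-2,3-dihydrofurans and, through positions 1 and 2, to a seven-membered carbocycle. That carbocycle also holds the CH2, a methine bearing a 4-hydroxyphenyl group, two carbons of the resorcinol ring B and furan 2 C3. There are five stereocentres: furan 1 is (2R,3R), furan 2 is (2S,3S) and the ring methine is (S). The two furans are mirror images of each other across the plane through positions 1 and 4 of ring A. The methine hydrogen is anti to the hydrogen at furan 2 C3, so the methine aryl group is pseudo-axial. Sensitive groups are the seven phenols and the two benzylic C2–O bonds of the furans, which ionise under strong acid. The synthesis is hard because ring A is crowded and because of a hidden symmetry: without the methine–ring B bond the bis-furan stilbene is a meso compound. The enantiomer is therefore decided only by which of the two 3,5-dioxygenated rings closes onto the methine, and these two rings must be made chemically different. The strategy rests on positions 6, 1 and 2 of ring A, which carry carbon substituents in a row with the CH2 in the middle. An aryl iodide at position 1 whose ortho position 6 is already filled by furan 1 C3 can be acylated at position 2 and vinylated at position 1 in one operation.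

## Retrosynthetic reasoning

**Deprotection (28 from 27 from 26).** The seven phenols are unmasked last. Five are methyl ethers, and the two on the furan 1 aryl ring are tosylates. The tosylates are not a convenience: with seven methyl ethers the precursor of the seven-membered ring would be meso and the ring closure would give the racemate. Basic cleavage of the sulfonates comes first, so that no free polyphenol meets hot base, and Lewis-acid ether cleavage comes last.

**Seven-membered ring (26 from 25).** The bond between the ring methine and ring B is cut. This reveals the E-stilbene of 25, whose protonation gives a 4-methoxybenzyl cation next to two resorcinol-type rings. Ring B is an ortho/para-activated dimethoxyarene; the bis-tosyloxy ring on furan 1 is switched off. The forward Friedel–Crafts closure has to choose ring B and set the methine centre. Cutting here leaves a stilbene on ring A, which an alkene coupling can deliver.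

**Furan 2 (25 from 21 and 23, through 24).** The O–C2 and C2–C3 bonds of furan 2 are cut in a (4+1) sense. This leads to o-quinone methide 24 and the benzylic ylide of sulfonium salt 23. Both stereocentres of the ring come from one reagent-controlled step, and the carbon framework needed is only a diaryl ketone on ring A. The precursor 21 must release 24 without acid, because a diarylmethyl cation next to the stilbene would close a five-membered ring. Carbonate 21 does this by anionic Boc migration. It comes from ketone 18 through phenol 19 and carbinol 20.

**Three-component assembly (18 from 13, 16 and 17).** The ring A–carbonyl bond at position 2 and the ring A–vinyl bond at position 1 are cut together. Iodide 13 has position 6 blocked by furan 1 C3 and a single ortho hydrogen at position 2, which is the substitution pattern a Catellani reaction requires. The coupling installs the ketone for furan 2 and the stilbene for the seven-membered ring at once. The oxygen at position 3 stays a methyl ether because it is the smallest group that can sit beside the C–H bond to be palladated.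

**Furan 1 (13 from 8 and 11, through 12).** The same (4+1) disconnection is used, here on a substrate without an alkene, so the sulfone 8 can be made under acid. Sulfone 8 comes from ketone 6 through carbinol 7. The (2R,5R) salt 11 is used here and the (2S,5S) salt 23 for furan 2, because the two furans have opposite absolute sense.

**Ketone (6 from 5; 5 from 2 and 3, through 4).** The aryl–carbonyl bond is cut as a Friedel–Crafts acylation of the symmetric iodoarene 3. Symmetry leaves only one competing position. Chelation-controlled demethylation then differentiates the two oxygens of ring A. Acid 2 comes from 1 by sulfonylation. Anhydride 16 comes from 14 and 15, and the salts 11 and 23 from thiolanes 9 and 22 with bromide 10.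

## Alternatives that were turned down

**Alternative 1:** The seven-membered ring is cut at both bonds to ring B. Forward, a fluoride-released aryne from silyl triflate A2 would insert into the C1–C2 bond of keto ester A1 by acyl-alkylation, giving dibenzosuberone ester A3. In its favour, two C–C bonds and the seven-membered ring form in one step, and the flanking methoxy group of the aryne steers the regiochemistry. It is stronger than the chosen route in how quickly the carbocycle appears. Against it, A3 is racemic at an epimerisable centre. Ring A of A3 still has a hydrogen at position 6, so furan 1 would have to be attached later at the most hindered C–H of the molecule. The ester and the ketone each need several steps and new stereocontrol to become furan 2 C2 and the aryl methine. The chosen route instead places all three carbon substituents of ring A early and closes every ring by a reaction of its own class.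

**Alternative 2:** The bond from ring B to furan 2 C3 is cut, with furan 2 taken back to a flat benzofuran. Forward, aryl bromide A4 would undergo palladium-catalysed syn arylpalladation across C2=C3 followed by hydride capture, giving the heptamethyl ether A5. In its favour, the trans relation in furan 2 follows from the syn addition, the ring closure is the last skeletal step, and only one global deprotection remains. It is stronger than the chosen route on one further point: ring B is already tied to the methine, so the meso problem never arises and no protecting-group differentiation is needed. Against it, A4 still needs ring A with its three contiguous carbon substituents, furan 1, and an enantiopure 1,1-diarylethyl centre carrying an ortho-bromoarene. The closure must form a seven-membered ring and a fully substituted C–Pd bond next to oxygen, and facial control would have to be relayed from the methine through a large ring. The chosen route answers the ring A problem directly and uses the cationic closure that this ring system is built for.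

**Alternative 3:** The methine–ring B and methine–carbonyl bonds are cut, leading back to the symmetric anthraquinone A6. Forward, Lewis-acid-promoted insertion of one equivalent of diazoalkane A7 into one carbonyl of A6 with aryl migration would give the ring-expanded enol A8. In its favour, A6 is symmetric and cheap, and the tricyclic carbon skeleton with all ring oxygens appears in one step. No route to the carbocycle is shorter, and here it beats the chosen strategy. Against it, the carbonyls of A6 are deactivated vinylogous esters with peri methoxy groups. Two different aryl carbons can migrate, and A7 is a labile electron-rich diazo compound. A8 has none of the five stereocentres, still needs both furans (furan 1 again at the hindered C–H of position 6), and needs a deoxygenation. The chosen route has a longer start, but its key step leaves a ketone and a stilbene exactly where furan 2 and the seven-membered ring are to form.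

Key step: step 8

## Route

Remark: (2R,5R)- and (2S,5S)-2,5-dimethylthiolane (9, 22) are taken as stock chiral reagents; each is otherwise two routine steps (bis-mesylation, then Na2S) from the commercial enantiomeric hexane-2,5-diol.

Step 1
Reactants: 1 3,5-dihydroxybenzoic acid
Product: 2 3,5-bis(4-methylbenzenesulfonyloxy)benzoic acid
Conditions: TsCl, aq. NaOH, THF, 0 °C to rt; then aq. HCl
Reagents that add atoms: 4-methylbenzenesulfonyl chloride, Cc1ccc(cc1)S(Cl)(=O)=O
Why: Schotten–Baumann sulfonylation of both phenoxides; any mixed carboxylic–sulfonic anhydride is hydrolysed in the basic medium, so acidification should return the free acid. The tosylates make this ring inert as a Friedel–Crafts nucleophile in step 13 and should survive every step up to step 14.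

Step 2
Reactants: 2 3,5-bis(4-methylbenzenesulfonyloxy)benzoic acid; 3 1-iodo-3,5-dimethoxybenzene
Product: 5 [3,5-bis(tosyloxy)phenyl](2-iodo-4,6-dimethoxyphenyl)methanone, via acid chloride 4 (not isolated)
Conditions: (COCl)2, cat. DMF, CH2Cl2, 0 °C to rt, evaporate; then 3, AlCl3, CH2Cl2, 0 °C
Reagents that add atoms: none
Why: Friedel–Crafts acylation; the two equivalent positions of 3 that are ortho to iodine and para to a methoxy group should react in preference to the position between the two methoxy groups. Iodine is meta to both donors, so ipso protonation and loss of iodine are not assisted.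

Step 3
Reactants: 5 [3,5-bis(tosyloxy)phenyl](2-iodo-4,6-dimethoxyphenyl)methanone
Product: 6 [3,5-bis(tosyloxy)phenyl](2-hydroxy-6-iodo-4-methoxyphenyl)methanone
Conditions: BCl3, CH2Cl2, −78 to 0 °C; aq. work-up
Reagents that add atoms: none
Why: Chelation-controlled demethylation; boron binds the ketone oxygen and the ortho methoxy oxygen in a six-membered chelate, so only that methyl group is cleaved by chloride. The para methoxy group, the later furan 2 oxygen, stays masked.

Step 4
Reactants: 6 [3,5-bis(tosyloxy)phenyl](2-hydroxy-6-iodo-4-methoxyphenyl)methanone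
Product: 8 2-{[3,5-bis(tosyloxy)phenyl](4-methylbenzenesulfonyl)methyl}-3-iodo-5-methoxyphenol (racemic), via carbinol 7 (not isolated)
Conditions: NaBH4, THF–MeOH, 0 °C to rt; then TolSO2Na, HCO2H–H2O, rt
Reagents that add atoms: sodium 4-methylbenzenesulfinate, Cc1ccc(cc1)S(=O)[O-].[Na+]
Why: Hydride reduction of the diaryl ketone, then acid ionisation of the ortho-hydroxy, para-methoxy benzhydrol and capture of the cation at sulfur by the sulfinate. The sulfone is a bench-stable o-quinone methide precursor that loses sulfinate under mild base; no alkene is present, so acid is safe here.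

Step 5
Reactants: 9 (2R,5R)-2,5-dimethylthiolane; 10 4-methoxybenzyl bromide
Product: 11 (2R,5R)-1-(4-methoxybenzyl)-2,5-dimethylthiolan-1-ium tetrafluoroborate
Conditions: NaBF4, CH2Cl2–H2O, rt
Reagents that add atoms: sodium tetrafluoroborate, [Na+].F[B-](F)(F)F
Why: SN2 S-alkylation of the sulfide; exchange of bromide for tetrafluoroborate in the two-phase medium pulls the reversible alkylation forward. The C2 symmetry of the thiolane means one sulfonium salt with no sulfur stereocentre.

Step 6
Reactants: 8 2-{[3,5-bis(tosyloxy)phenyl](4-methylbenzenesulfonyl)methyl}-3-iodo-5-methoxyphenol; 11 (2R,5R)-1-(4-methoxybenzyl)-2,5-dimethylthiolan-1-ium tetrafluoroborate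
Product: 13 (2R,3R)-3-[3,5-bis(tosyloxy)phenyl]-4-iodo-6-methoxy-2-(4-methoxyphenyl)-2,3-dihydro-1-benzofuran, via o-quinone methide 12 (not isolated)
Conditions: Cs2CO3, MeCN, −20 °C to rt
Reagents that add atoms: none
Why: Proposed new method: the closest known reaction type is the (4+1) annulation of o-quinone methides with sulfonium ylides, shown mainly with achiral or carbonyl-stabilised ylides, and the asymmetric transfer of benzylidene groups from chiral sulfonium salts to aldehydes; here the two are combined. Carbonate releases 12 from the sulfone and the ylide from 11, the ylide adds through the face left open by the thiolane methyl groups to the exocyclic carbon, and the anti betaine closes by SN2 displacement of the sulfide by the phenoxide, which should give the trans ring; by analogy with benzylidene transfer from this sulfide to aldehydes the (2R,5R) salt is expected to give the (2R,3R) product, and if the sense proved opposite salts 11 and 23 would simply exchange roles.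

Step 7
Reactants: 14 3,5-dimethoxybenzoic acid; 15 3,5-dimethoxybenzoyl chloride
Product: 16 3,5-dimethoxybenzoic anhydride
Conditions: Et3N, CH2Cl2, 0 °C to rt
Reagents that add atoms: none
Why: Acylation of the carboxylate by the acid chloride, a standard anhydride synthesis.

Step 8
Reactants: 13 (2R,3R)-3-[3,5-bis(tosyloxy)phenyl]-4-iodo-6-methoxy-2-(4-methoxyphenyl)-2,3-dihydro-1-benzofuran; 16 3,5-dimethoxybenzoic anhydride; 17 4-methoxystyrene
Product: 18 [(2R,3R)-3-[3,5-bis(tosyloxy)phenyl]-6-methoxy-2-(4-methoxyphenyl)-4-[(E)-2-(4-methoxyphenyl)ethenyl]-2,3-dihydro-1-benzofuran-5-yl](3,5-dimethoxyphenyl)methanone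
Conditions: Pd(OAc)2 (cat.), tri(2-furyl)phosphine, norbornene, Cs2CO3, toluene, 100 °C
Reagents that add atoms: none
Why: Catellani reaction with ortho acylation and ipso Mizoroki–Heck termination, a known combination for ortho-substituted aryl iodides, carboxylic anhydrides and terminal alkenes. Zerovalent palladium inserts into the C4–I bond of 13, norbornene inserts syn into the aryl–palladium bond, and carbonate-assisted palladation of the C5–H bond gives the five-membered aryl–norbornyl palladacycle. The anhydride adds oxidatively to give a tetravalent palladium acyl species and reductive elimination forms the C5–acyl bond; with both ortho positions filled, β-carbon elimination expels norbornene and leaves divalent arylpalladium at C4. Syn insertion of 17 with the aryl group going to the terminal carbon, then syn β-hydride elimination, gives the E-stilbene, and base returns zerovalent palladium. No ring is closed and no stereocentre is formed; the two existing centres lie outside the reacting atoms and have no hydrogen acidic enough for carbonate. The selectivity needed is a single site of palladation, secured because C3a is the blocked ortho position and C5 carries the only ortho hydrogen, and acylation before alkene capture, secured by the much faster insertion of strained norbornene than of the styrene. The aryl tosylates should not react with a tri(2-furyl)phosphine palladium catalyst. The demanding point is that the C5–H bond is flanked by the 6-methoxy group, which is why the smallest possible oxygen substituent is kept there.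

Step 9
Reactants: 18 the ketone from step 8
Product: 19 [(2R,3R)-3-[3,5-bis(tosyloxy)phenyl]-6-hydroxy-2-(4-methoxyphenyl)-4-[(E)-2-(4-methoxyphenyl)ethenyl]-2,3-dihydro-1-benzofuran-5-yl](3,5-dimethoxyphenyl)methanone
Conditions: BCl3, CH2Cl2, −78 °C; aq. work-up
Reagents that add atoms: none
Why: Chelation-controlled demethylation as in step 3; only the 6-methoxy group is ortho to the ketone, while the ring B and anisyl ethers cannot chelate. The low temperature is meant to spare the benzylic C2–O bond and the stilbene.

Step 10
Reactants: 19 the 6-hydroxy ketone from step 9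
Product: 21 tert-butyl carbonate of the 6-hydroxy group of (2R,3R)-3-[3,5-bis(tosyloxy)phenyl]-5-[(3,5-dimethoxyphenyl)(hydroxy)methyl]-2-(4-methoxyphenyl)-4-[(E)-2-(4-methoxyphenyl)ethenyl]-2,3-dihydro-1-benzofuran-6-ol (both carbinol epimers), via carbinol 20 (not isolated)
Conditions: NaBH4, THF–MeOH, 0 °C, work-up at pH 7; then Boc2O, K2CO3, cat. 18-crown-6, THF, 0 °C
Reagents that add atoms: di-tert-butyl dicarbonate, CC(C)(C)OC(=O)OC(=O)OC(C)(C)C
Why: Ketone reduction followed by chemoselective O-acylation of the phenoxide, which is far more nucleophilic than the hindered secondary alcohol. The carbinol never meets acid, because its cation would add to the neighbouring stilbene in a Nazarov-type closure to an indane.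

Step 11
Reactants: 22 (2S,5S)-2,5-dimethylthiolane; 10 4-methoxybenzyl bromide
Product: 23 (2S,5S)-1-(4-methoxybenzyl)-2,5-dimethylthiolan-1-ium tetrafluoroborate
Conditions: NaBF4, CH2Cl2–H2O, rt
Reagents that add atoms: sodium tetrafluoroborate, [Na+].F[B-](F)(F)F
Why: Same S-alkylation and anion exchange as in step 5, with the enantiomeric sulfide.

Step 12
Reactants: 21 the phenol carbonate from step 10; 23 (2S,5S)-1-(4-methoxybenzyl)-2,5-dimethylthiolan-1-ium tetrafluoroborate
Product: 25 bis-dihydrobenzofuran stilbene: ring A carrying furan 1 [(2R,3R); C3 aryl 3,5-bis(tosyloxy)phenyl; C2 aryl An], furan 2 [(2S,3S); C3 aryl 3,5-dimethoxyphenyl; C2 aryl An] and the (E)-2-(4-methoxyphenyl)ethenyl group at position 1, via o-quinone methide 24 (not isolated)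
Conditions: NaN(SiMe3)2 (2 equiv), THF, −78 to 0 °C
Reagents that add atoms: none
Why: Proposed new method: the closest known reaction types are the anionic generation of o-quinone methides from phenol carbonates of salicyl alcohols (alkoxide formation, Boc migration, loss of tert-butyl carbonate) and the sulfonium ylide (4+1) annulation of step 6; here a chiral benzylic ylide intercepts 24 on a substrate that already holds furan 1. One equivalent of base forms the alkoxide and the other the ylide; the ylide from 23 should add with the face selectivity opposite to that of 11 and the anti betaine should close by SN2 to the trans (2S,3S) ring, the reagent overriding the weak bias of the distant furan 1; exactly two equivalents of base are used so that the benzylic C3–H of furan 1 is not deprotonated.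

Step 13
Reactants: 25 the bis-dihydrobenzofuran stilbene from step 12
Product: 26 hexacyclic pentamethyl ether bis-tosylate: the target skeleton with An groups on the ring methine (S) and on both furan C2 atoms, two methoxy groups on ring B and two tosyloxy groups on the furan 1 aryl ring
Conditions: TFA, CH2Cl2, 0 °C to rt, dilute
Reagents that add atoms: none
Why: Friedel–Crafts alkylation closing the seven-membered ring: protonation of the stilbene at the CH next to ring A gives the 4-methoxybenzyl cation, and only ring B is nucleophilic because the bis-tosyloxy ring is deactivated, which fixes the enantiomer. The methine centre is set by A(1,3) strain: its hydrogen takes the position in the plane of ring B beside the ortho methoxy group and the aryl group goes pseudo-axial, which is the (S) centre with H anti to H-3 of furan 2. Reversible ionisation of this doubly benzylic bond should let the same epimer accumulate.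

Step 14
Reactants: 26 the pentamethyl ether bis-tosylate from step 13
Product: 27 pentamethyl ether of the target with a free 3,5-dihydroxyphenyl group on furan 1 C3
Conditions: KOH, MeOH–THF, 60 °C; then aq. HCl
Reagents that add atoms: none
Why: Hydroxide or methoxide attack at sulfur cleaves the two aryl sulfonates. The methyl ethers, the dihydrofurans and the non-acidic stereocentres should not be affected.

Step 15
Reactants: 27 the diphenol pentamethyl ether from step 14
Product: 28 target, furan 1 (2R,3R), furan 2 (2S,3S), ring methine (S), seven free phenols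
Conditions: BBr3, CH2Cl2, −78 °C to rt; then MeOH, H2O
Reagents that add atoms: none
Why: Lewis-acid cleavage of the five aryl methyl ethers by bromide attack on the boron-activated methyl groups. The trans dihydrofurans are the thermodynamic isomers, so a reversible opening of the benzylic C–O bonds should return the same configuration.

## Compound list

1 | 3,5-dihydroxybenzoic acid | OC(=O)c1cc(O)cc(O)c1 | starting material
2 | 3,5-bis(4-methylbenzenesulfonyloxy)benzoic acid | OC(=O)c1cc(OS(=O)(=O)c2ccc(C)cc2)cc(OS(=O)(=O)c2ccc(C)cc2)c1 | intermediate
3 | 1-iodo-3,5-dimethoxybenzene | COc1cc(I)cc(OC)c1 | starting material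
4 | 3,5-bis(tosyloxy)benzoyl chloride | ClC(=O)c1cc(OS(=O)(=O)c2ccc(C)cc2)cc(OS(=O)(=O)c2ccc(C)cc2)c1 | intermediate
5 | [3,5-bis(tosyloxy)phenyl](2-iodo-4,6-dimethoxyphenyl)methanone | COc1cc(OC)c(C(=O)c2cc(OS(=O)(=O)c3ccc(C)cc3)cc(OS(=O)(=O)c3ccc(C)cc3)c2)c(I)c1 | intermediate
6 | [3,5-bis(tosyloxy)phenyl](2-hydroxy-6-iodo-4-methoxyphenyl)methanone | COc1cc(O)c(C(=O)c2cc(OS(=O)(=O)c3ccc(C)cc3)cc(OS(=O)(=O)c3ccc(C)cc3)c2)c(I)c1 | intermediate
7 | [3,5-bis(tosyloxy)phenyl](2-hydroxy-6-iodo-4-methoxyphenyl)methanol, racemic | COc1cc(O)c(C(O)c2cc(OS(=O)(=O)c3ccc(C)cc3)cc(OS(=O)(=O)c3ccc(C)cc3)c2)c(I)c1 | intermediate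
8 | 2-{[3,5-bis(tosyloxy)phenyl](4-methylbenzenesulfonyl)methyl}-3-iodo-5-methoxyphenol, racemic | COc1cc(O)c(C(c2cc(OS(=O)(=O)c3ccc(C)cc3)cc(OS(=O)(=O)c3ccc(C)cc3)c2)S(=O)(=O)c2ccc(C)cc2)c(I)c1 | intermediate
9 | (2R,5R)-2,5-dimethylthiolane | C[C@@H]1CC[C@@H](C)S1 | starting material
10 | 4-methoxybenzyl bromide | COc1ccc(CBr)cc1 | starting material
11 | (2R,5R)-1-(4-methoxybenzyl)-2,5-dimethylthiolan-1-ium tetrafluoroborate | C[C@@H]1CC[C@@H](C)[S+]1Cc1ccc(OC)cc1.F[B-](F)(F)F | intermediate
12 | 6-{[3,5-bis(tosyloxy)phenyl]methylidene}-5-iodo-3-methoxycyclohexa-2,4-dien-1-one (o-quinone methide) | O=C1C=C(OC)C=C(I)C1=Cc1cc(OS(=O)(=O)c2ccc(C)cc2)cc(OS(=O)(=O)c2ccc(C)cc2)c1 | intermediate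
13 | (2R,3R)-3-[3,5-bis(tosyloxy)phenyl]-4-iodo-6-methoxy-2-(4-methoxyphenyl)-2,3-dihydro-1-benzofuran | COc1cc2c(c(I)c1)[C@@H](c1cc(OS(=O)(=O)c3ccc(C)cc3)cc(OS(=O)(=O)c3ccc(C)cc3)c1)[C@H](c1ccc(OC)cc1)O2 | intermediate
14 | 3,5-dimethoxybenzoic acid | COc1cc(cc(OC)c1)C(=O)O | starting material
15 | 3,5-dimethoxybenzoyl chloride | COc1cc(cc(OC)c1)C(Cl)=O | starting material
16 | 3,5-dimethoxybenzoic anhydride | COc1cc(OC)cc(c1)C(=O)OC(=O)c1cc(OC)cc(OC)c1 | intermediate
17 | 4-methoxystyrene | COc1ccc(C=C)cc1 | starting material
18 | [(2R,3R)-3-[3,5-bis(tosyloxy)phenyl]-6-methoxy-2-(4-methoxyphenyl)-4-[(E)-2-(4-methoxyphenyl)ethenyl]-2,3-dihydro-1-benzofuran-5-yl](3,5-dimethoxyphenyl)methanone | COc1cc2c(c(/C=C/c3ccc(OC)cc3)c1C(=O)c1cc(OC)cc(OC)c1)[C@@H](c1cc(OS(=O)(=O)c3ccc(C)cc3)cc(OS(=O)(=O)c3ccc(C)cc3)c1)[C@H](c1ccc(OC)cc1)O2 | intermediate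
19 | 6-hydroxy analogue of 18 | Oc1cc2c(c(/C=C/c3ccc(OC)cc3)c1C(=O)c1cc(OC)cc(OC)c1)[C@@H](c1cc(OS(=O)(=O)c3ccc(C)cc3)cc(OS(=O)(=O)c3ccc(C)cc3)c1)[C@H](c1ccc(OC)cc1)O2 | intermediate
20 | carbinol from 19, (2R,3R), both epimers at the carbinol carbon | Oc1cc2c(c(/C=C/c3ccc(OC)cc3)c1C(O)c1cc(OC)cc(OC)c1)[C@@H](c1cc(OS(=O)(=O)c3ccc(C)cc3)cc(OS(=O)(=O)c3ccc(C)cc3)c1)[C@H](c1ccc(OC)cc1)O2 | intermediate
21 | 6-O-tert-butoxycarbonyl derivative of 20 | CC(C)(C)OC(=O)Oc1cc2c(c(/C=C/c3ccc(OC)cc3)c1C(O)c1cc(OC)cc(OC)c1)[C@@H](c1cc(OS(=O)(=O)c3ccc(C)cc3)cc(OS(=O)(=O)c3ccc(C)cc3)c1)[C@H](c1ccc(OC)cc1)O2 | intermediate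
22 | (2S,5S)-2,5-dimethylthiolane | C[C@H]1CC[C@H](C)S1 | starting material
23 | (2S,5S)-1-(4-methoxybenzyl)-2,5-dimethylthiolan-1-ium tetrafluoroborate | C[C@H]1CC[C@H](C)[S+]1Cc1ccc(OC)cc1.F[B-](F)(F)F | intermediate
24 | o-quinone methide from 21: (2R,3R)-dihydrobenzofuran-6-one with 5-(3,5-dimethoxybenzylidene) and 4-[(E)-4-methoxystyryl] groups | O=C1C=C2O[C@@H](c3ccc(OC)cc3)[C@H](c3cc(OS(=O)(=O)c4ccc(C)cc4)cc(OS(=O)(=O)c4ccc(C)cc4)c3)C2=C(/C=C/c2ccc(OC)cc2)C1=Cc1cc(OC)cc(OC)c1 | intermediate
25 | bis-dihydrobenzofuran stilbene, furan 1 (2R,3R) with 3,5-bis(tosyloxy)phenyl, furan 2 (2S,3S) with 3,5-dimethoxyphenyl, E-stilbene at position 1 | COc1ccc(/C=C/c2c3c(cc4c2[C@@H](c2cc(OS(=O)(=O)c5ccc(C)cc5)cc(OS(=O)(=O)c5ccc(C)cc5)c2)[C@H](c2ccc(OC)cc2)O4)O[C@H](c2ccc(OC)cc2)[C@H]3c2cc(OC)cc(OC)c2)cc1 | intermediate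
26 | hexacyclic pentamethyl ether bis-tosylate, ring methine (S) | COc1ccc([C@@H]2Cc3c4c(cc5c3[C@@H](c3cc(OS(=O)(=O)c6ccc(C)cc6)cc(OS(=O)(=O)c6ccc(C)cc6)c3)[C@H](c3ccc(OC)cc3)O5)O[C@H](c3ccc(OC)cc3)[C@H]4c3cc(OC)cc(OC)c32)cc1 | intermediate
27 | pentamethyl ether of the target with free 3,5-dihydroxyphenyl on furan 1 | COc1ccc([C@@H]2Cc3c4c(cc5c3[C@@H](c3cc(O)cc(O)c3)[C@H](c3ccc(OC)cc3)O5)O[C@H](c3ccc(OC)cc3)[C@H]4c3cc(OC)cc(OC)c32)cc1 | intermediate
28 | CNP0136963.1 | Oc1ccc([C@@H]2Cc3c4c(cc5c3[C@@H](c3cc(O)cc(O)c3)[C@H](c3ccc(O)cc3)O5)O[C@H](c3ccc(O)cc3)[C@H]4c3cc(O)cc(O)c32)cc1 | target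

## Step count and least certain steps

Total: 15 steps. Longest linear sequence: 12 steps (1, 2, 3, 4, 6, 8, 9, 10, 12, 13, 14, 15).

**Step 6 (proposed method).** The most likely failure is poor face discrimination of the benzylic ylide, or leakage between the two betaines. Either would lower the enantiomeric purity or give cis product. O-benzylation of the phenoxide by the sulfonium salt may also compete. Fallback, known chemistry: from 8, the same annulation with the achiral salt (4-methoxybenzyl)dimethylsulfonium tetrafluoroborate F1 (from dimethyl sulfide, 10 and NaBF4) should give trans product as the racemate, that is 13 together with its (2S,3S) enantiomer F2. Preparative chromatography on a chiral stationary phase separates them, and the route is rejoined at 13.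

**Step 12 (proposed method).** Reagent control may be too weak against the existing furan 1, giving the furan 2 diastereomer. Excess base may also deprotonate C3–H of furan 1 and open that ring by elimination. Fallback, known chemistry: from 21, annulation with the achiral salt F1 under carbonate-free, stoichiometric base should give the two trans diastereomers, 25 and its (2R,3R)-furan 2 isomer F3. These are diastereomers and are separated on silica. The route is rejoined at 25.

**Step 8 (key step).** Palladation of the C5–H bond beside the methoxy group may be too slow. The arylpalladium species would then couple with the styrene directly, giving the stilbene without the acyl group, or keep norbornene in the product. Fallback: from 13, Friedel–Crafts acylation with 15 and SnCl4 at low temperature at C5 (ortho to iodine, para to the ring oxygen, the same preference as in step 2) to iodo ketone F4. A Mizoroki–Heck coupling of F4 with 17 (Pd(OAc)2, tri-o-tolylphosphine, K2CO3, DMF) then rejoins the route at 18.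

**Step 13.** Protic acid may ionise the benzylic C2–O bonds of the furans in competition with alkene protonation, leading to skeletal isomerisation, or the methine may form as a mixture of epimers. Fallback: from 25, epoxidation of the stilbene with dimethyldioxirane to epoxide F5. Ring closure with BF3·OEt2 at −78 °C by opening at the anisyl-bearing carbon gives alcohol F6. Its thiocarbonylimidazolide F7 is reduced with Bu3SnH in a Barton–McCombie deoxygenation, and the route is rejoined at 26.

**Step 15.** Fivefold Lewis-acid demethylation may open the dihydrofurans or stop short of completion, with rearrangement of the benzylic cations so formed. Fallback: from 26, nucleophilic cleavage with excess EtSNa in DMF at 140 °C, which removes the methyl groups by SN2 at carbon and the tosyl groups by attack at sulfur, arrives directly at 28. No new compound is made.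

## Further compounds

F1 | step 6 | (4-methoxybenzyl)dimethylsulfonium tetrafluoroborate | COc1ccc(C[S+](C)C)cc1.F[B-](F)(F)F
F2 | step 6 | (2S,3S)-enantiomer of 13, formed with 13 as the racemate | COc1cc2c(c(I)c1)[C@H](c1cc(OS(=O)(=O)c3ccc(C)cc3)cc(OS(=O)(=O)c3ccc(C)cc3)c1)[C@@H](c1ccc(OC)cc1)O2
F3 | step 12 | diastereomer of 25 with (2R,3R)-configured furan 2 | COc1ccc(/C=C/c2c3c(cc4c2[C@@H](c2cc(OS(=O)(=O)c5ccc(C)cc5)cc(OS(=O)(=O)c5ccc(C)cc5)c2)[C@H](c2ccc(OC)cc2)O4)O[C@@H](c2ccc(OC)cc2)[C@@H]3c2cc(OC)cc(OC)c2)cc1
F4 | step 8 | [(2R,3R)-3-[3,5-bis(tosyloxy)phenyl]-4-iodo-6-methoxy-2-(4-methoxyphenyl)-2,3-dihydro-1-benzofuran-5-yl](3,5-dimethoxyphenyl)methanone | COc1cc2c(c(I)c1C(=O)c1cc(OC)cc(OC)c1)[C@@H](c1cc(OS(=O)(=O)c3ccc(C)cc3)cc(OS(=O)(=O)c3ccc(C)cc3)c1)[C@H](c1ccc(OC)cc1)O2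
F5 | step 13 | trans-epoxide of the stilbene of 25, both epoxide diastereomers | COc1ccc(C2OC2c2c3c(cc4c2[C@@H](c2cc(OS(=O)(=O)c5ccc(C)cc5)cc(OS(=O)(=O)c5ccc(C)cc5)c2)[C@H](c2ccc(OC)cc2)O4)O[C@H](c2ccc(OC)cc2)[C@H]3c2cc(OC)cc(OC)c2)cc1
F6 | step 13 | 26 with a hydroxy group on the ring CH2 carbon, configuration at that carbon open | COc1ccc([C@@H]2C(O)c3c4c(cc5c3[C@@H](c3cc(OS(=O)(=O)c6ccc(C)cc6)cc(OS(=O)(=O)c6ccc(C)cc6)c3)[C@H](c3ccc(OC)cc3)O5)O[C@H](c3ccc(OC)cc3)[C@H]4c3cc(OC)cc(OC)c32)cc1
F7 | step 13 | O-(imidazol-1-ylthiocarbonyl) derivative of F6 | COc1ccc([C@@H]2C(OC(=S)n7ccnc7)c3c4c(cc5c3[C@@H](c3cc(OS(=O)(=O)c6ccc(C)cc6)cc(OS(=O)(=O)c6ccc(C)cc6)c3)[C@H](c3ccc(OC)cc3)O5)O[C@H](c3ccc(OC)cc3)[C@H]4c3cc(OC)cc(OC)c32)cc1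
F0 | step 15 | none | none
A1 | alternative 1 | methyl 5,7-dimethoxy-2-oxo-2,3-dihydro-1H-indene-1-carboxylate | COC(=O)C1C(=O)Cc2cc(OC)cc(OC)c12
A2 | alternative 1 | 3,5-dimethoxy-2-(trimethylsilyl)phenyl trifluoromethanesulfonate | COc1cc(OC)c([Si](C)(C)C)c(OS(=O)(=O)C(F)(F)F)c1
A3 | alternative 1 | tetramethoxy dibenzosuberone ester, racemic at the ester-bearing carbon, one sense drawn | COC(=O)[C@@H]1c2c(OC)cc(OC)cc2CC(=O)c2c(OC)cc(OC)cc21
A4 | alternative 2 | 2-aryl benzofuran carrying furan 1 and the (S)-1-(2-bromo-4,6-dimethoxyphenyl)-1-(4-methoxyphenyl)ethyl side chain | COc1ccc([C@@H](c2c(Br)cc(OC)cc2OC)Cc2c3cc(-c4ccc(OC)cc4)oc3cc3c2[C@@H](c2cc(OC)cc(OC)c2)[C@H](c2ccc(OC)cc2)O3)cc1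
A5 | alternative 2 | heptamethyl ether of the target | COc1ccc([C@@H]2Cc3c4c(cc5c3[C@@H](c3cc(OC)cc(OC)c3)[C@H](c3ccc(OC)cc3)O5)O[C@H](c3ccc(OC)cc3)[C@H]4c3cc(OC)cc(OC)c32)cc1
A6 | alternative 3 | 1,3,5,7-tetramethoxyanthracene-9,10-dione | COc1cc(OC)c2C(=O)c3cc(OC)cc(OC)c3C(=O)c2c1
A7 | alternative 3 | 1-(diazomethyl)-4-methoxybenzene | COc1ccc(C=[N+]=[N-])cc1
A8 | alternative 3 | ring-expanded aryl dibenzotropone, enol form | COc1ccc(C2=C(O)c3cc(OC)cc(OC)c3C(=O)c3cc(OC)cc(OC)c32)cc1
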